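The route rests on disconnecting the bond between the methyl-bearing quaternary cyclopentane carbon (C8) and the side-chain methine (C14). A reductive photoredox Giese coupling joins the tertiary C8 radical of a cis-fused 5/7 hydroazulene (from its N-acyloxyphthalimide) to a (5S)-menthyloxybutenolide that already carries the CH2CO2H arm. The step exploits that C14, C13 and their two CH2O carbons (C15, C16) map onto the β-carbon, α-carbon, acetal carbon and carbonyl of a butenolide: one operation forms C8–C14 and sets quaternary C8 (convex face of the bicycle), C14 (anti to the acetal alkoxy) and C13 (hydrogen transfer anti to C8). Hydride reduction with relactonisation, enolate hydroxylation and acetylation complete the target.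

Key step: step 14

Atom labels used below: C5 and C9 are the ring-fusion CH carbons (C5 next to the CMe2 carbon C4, C9 next to C8 and to the methylidene carbon C10); C6 and C7 are the cyclopentane CH2 groups; C14 is the side-chain CH and C15 its CH2O; C13 is the lactone CH, C16 the lactone OCH2, C11 the lactone C=O and C12 the CH–OAc carbon.
Assumption: the (5S)-d-menthyloxy enantiomer of 5-(menthyloxy)furan-2(5H)-one is taken as commercially available, like its (5R)-l-menthyloxy antipode.

Step 1
Reactants: 1 3-methylcyclohex-2-en-1-one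
Product: 2 [(3,3-dimethylcyclohex-1-en-1-yl)oxy]trimethylsilane
Conditions: MeMgBr, CuBr·SMe2 (5 mol %), TMSCl, DMPU, THF, −78 → 0 °C
Reagents that add atoms: methylmagnesium bromide C[Mg]Br; chlorotrimethylsilane C[Si](C)(C)Cl
Why: Copper-catalysed, TMSCl-accelerated conjugate addition builds the future C4 gem-dimethyl carbon, and in situ silylation of the enolate fixes the enol ether double bond next to that carbon.

Step 2
Reactants: 2 [(3,3-dimethylcyclohex-1-en-1-yl)oxy]trimethylsilane
Product: 3 [(5,5-dimethylbicyclo[4.1.0]heptan-1-yl)oxy]trimethylsilane (racemic)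
Conditions: Et2Zn, CH2I2, CH2Cl2, 0 °C → rt
Reagents that add atoms: diiodomethane ICI
Why: Simmons–Smith cyclopropanation of the electron-rich silyl enol ether should be facile; the two new stereocentres form as a racemate and are destroyed in step 3.

Step 3
Reactants: 3 [(5,5-dimethylbicyclo[4.1.0]heptan-1-yl)oxy]trimethylsilane
Product: 5 4,4-dimethylcyclohept-2-en-1-one, via 3-chloro-4,4-dimethylcycloheptan-1-one 4 (not isolated)
Conditions: FeCl3, DMF, 0 °C → rt; then NaOAc, MeOH, reflux
Reagents that add atoms: none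
Why: Saegusa–Ito ring expansion, in which Fe(III) oxidation opens the internal cyclopropane bond to a β-keto radical that is chlorinated, and E1cB loss of HCl gives the cycloheptenone with the gem-dimethyl carbon in the γ-position.

Step 4
Reactants: 5 4,4-dimethylcyclohept-2-en-1-one; 6 ethyl 4-iodobutanoate
Product: 9 ethyl 4-[(1R)-2,2-dimethyl-6-{[(trifluoromethyl)sulfonyl]oxy}cyclohept-6-en-1-yl]butanoate, via bis(4-ethoxy-4-oxobutyl)zinc 7 (not isolated), via zinc enolate 8 (not isolated)
Conditions: 6, Et2Zn, CuI (cat.), 50 °C, then volatiles removed; 5, Cu(OTf)2 (2 mol %), (S,R,R)-BINOL bis(1-phenylethyl)amine phosphoramidite (4 mol %), toluene, −30 °C; then Tf2O, −30 → 0 °C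
Reagents that add atoms: trifluoromethanesulfonic anhydride O=S(=O)(OS(=O)(=O)C(F)(F)F)C(F)(F)F
Why: Copper/phosphoramidite-catalysed asymmetric conjugate addition of the functionalised dialkylzinc sets C5 (the ligand series that gives (S)-3-ethylcyclohexanone from cyclohexenone delivers the chain to the face that is R here), and O-triflation of the regiodefined zinc enolate stores the C9=C10 double bond.

Step 5
Reactants: 9 ethyl 4-[(1R)-2,2-dimethyl-6-{[(trifluoromethyl)sulfonyl]oxy}cyclohept-6-en-1-yl]butanoate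
Product: 10 ethyl 4-[(1R)-6-(hydroxymethyl)-2,2-dimethylcyclohept-6-en-1-yl]butanoate
Conditions: Bu3SnCH2OH, Pd(PPh3)4 (5 mol %), LiCl, 1,4-dioxane, 95 °C
Reagents that add atoms: (tributylstannyl)methanol CCCC[Sn](CCCC)(CCCC)CO
Why: Stille hydroxymethylation of the alkenyl triflate installs the future methylidene carbon on C10 without touching the ester or C5.

Step 6
Reactants: 10 ethyl 4-[(1R)-6-(hydroxymethyl)-2,2-dimethylcyclohept-6-en-1-yl]butanoate
Product: 11 ethyl 4-[(1R)-6-(chloromethyl)-2,2-dimethylcyclohept-6-en-1-yl]butanoate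
Conditions: PPh3, NCS, THF, 0 °C
Reagents that add atoms: N-chlorosuccinimide O=C1CCC(=O)N1Cl
Why: Appel-type chlorination of the primary allylic alcohol by SN2 displacement of the oxyphosphonium gives the allylic chloride without allylic transposition.

Step 7
Reactants: 11 ethyl 4-[(1R)-6-(chloromethyl)-2,2-dimethylcyclohept-6-en-1-yl]butanoate
Product: 12 ethyl (3aR,8aR)-4,4-dimethyl-8-methylidenedecahydroazulene-1-carboxylate (cis-fused, mixture of C1 epimers)
Conditions: KHMDS, THF (0.01 M), −78 → 0 °C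
Reagents that add atoms: none
Why: Intramolecular SN2′ enolate alkylation (5-exo) closes the cyclopentane and unveils the exocyclic methylidene; the three-atom tether on C5 can reach only the syn face of C9, so the ring fusion must be cis, and the epimeric ester carbon is erased in step 9.

Step 8
Reactants: 12 ethyl (3aR,8aR)-4,4-dimethyl-8-methylidenedecahydroazulene-1-carboxylate
Product: 13 (3aR,8aR)-4,4-dimethyl-8-methylidenedecahydroazulene-1-carboxylic acid (C1 epimers)
Conditions: LiOH·H2O, THF/MeOH/H2O, 50 °C; then 1 M HCl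
Reagents that add atoms: lithium hydroxide [Li+].[OH-]
Why: Saponification of the still secondary, unhindered ester is easy at this stage and avoids hydrolysing a neopentyl-type quaternary ester later.

Step 9
Reactants: 13 (3aR,8aR)-4,4-dimethyl-8-methylidenedecahydroazulene-1-carboxylic acid
Product: 14 (1S,3aR,8aS)-1,4,4-trimethyl-8-methylidenedecahydroazulene-1-carboxylic acid
Conditions: LDA (2.3 equiv), THF/DMPU, 0 °C; then MeI, −78 → 0 °C; 1 M HCl
Reagents that add atoms: iodomethane CI
Why: Alkylation of the carboxylic acid dianion makes C8 quaternary, with methyl iodide expected on the convex face anti to C10; this configuration is inconsequential because step 14 planarises C8.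

Step 10
Reactants: 14 (1S,3aR,8aS)-1,4,4-trimethyl-8-methylidenedecahydroazulene-1-carboxylic acid
Product: 15 1,3-dioxoisoindolin-2-yl (1S,3aR,8aS)-1,4,4-trimethyl-8-methylidenedecahydroazulene-1-carboxylate
Conditions: N-hydroxyphthalimide, DIC, DMAP (cat.), CH2Cl2, rt
Reagents that add atoms: N-hydroxyphthalimide O=C1c2ccccc2C(=O)N1O
Why: Carbodiimide esterification, which is reliable for tertiary acids, gives the redox-active ester needed for reductive radical generation.

Step 11
Reactants: 16 (5S)-5-{[(1S,2R,5S)-5-methyl-2-(propan-2-yl)cyclohexyl]oxy}furan-2(5H)-one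
Product: 18 (5S)-3-bromo-5-{[(1S,2R,5S)-5-methyl-2-(propan-2-yl)cyclohexyl]oxy}furan-2(5H)-one, via 3,4-dibromo lactone 17 (not isolated)
Conditions: Br2, CH2Cl2, 0 °C; then Et3N, 0 °C
Reagents that add atoms: bromine BrBr
Why: Bromine addition followed by E1cB loss of HBr through the acidic α-hydrogen gives the α-bromobutenolide, with the acetal stereocentre untouched under the brief, cold amine treatment.

Step 12
Reactants: 18 (5S)-3-bromo-5-{[(1S,2R,5S)-5-methyl-2-(propan-2-yl)cyclohexyl]oxy}furan-2(5H)-one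
Product: 19 tert-butyl 2-[(5S)-5-{[(1S,2R,5S)-5-methyl-2-(propan-2-yl)cyclohexyl]oxy}-2-oxo-2,5-dihydrofuran-3-yl]acetate
Conditions: BrZnCH2CO2t-Bu, Pd(PPh3)4 (5 mol %), THF, 50 °C
Reagents that add atoms: (2-tert-butoxy-2-oxoethyl)zinc bromide CC(C)(C)OC(=O)C[Zn]Br
Why: Negishi coupling of the electron-poor alkenyl bromide with the weakly basic Reformatsky reagent attaches the C12–C11 arm to the future C13 without conjugate addition.

Step 13
Reactants: 19 tert-butyl 2-[(5S)-5-{[(1S,2R,5S)-5-methyl-2-(propan-2-yl)cyclohexyl]oxy}-2-oxo-2,5-dihydrofuran-3-yl]acetate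
Product: 20 2-[(5S)-5-{[(1S,2R,5S)-5-methyl-2-(propan-2-yl)cyclohexyl]oxy}-2-oxo-2,5-dihydrofuran-3-yl]acetic acid
Conditions: TFA/CH2Cl2 (1:4), 0 °C → rt
Reagents that add atoms: none
Why: Acidolysis of the tert-butyl ester is done before the coupling, while no acid-labile methylidene group is present, and leaves the acid-stable acyloxy acetal intact.

Step 14
Reactants: 15 1,3-dioxoisoindolin-2-yl (1S,3aR,8aS)-1,4,4-trimethyl-8-methylidenedecahydroazulene-1-carboxylate; 20 2-[(5S)-5-{[(1S,2R,5S)-5-methyl-2-(propan-2-yl)cyclohexyl]oxy}-2-oxo-2,5-dihydrofuran-3-yl]acetic acid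
Product: 23 2-[(3R,4R,5S)-5-{[(1S,2R,5S)-5-methyl-2-(propan-2-yl)cyclohexyl]oxy}-2-oxo-4-[(1R,3aR,8aS)-1,4,4-trimethyl-8-methylidenedecahydroazulen-1-yl]oxolan-3-yl]acetic acid, via C8 tertiary radical 21 (not isolated), via C13 lactone radical 22 (not isolated)
Conditions: Ru(bpy)3(BF4)2 (1 mol %), Hantzsch ester (1.5 equiv), i-Pr2NEt·HBF4 (1 equiv), CH2Cl2, blue LEDs, rt
Reagents that add atoms: none
Why: Photoexcited Ru(II) is reduced by the Hantzsch ester to Ru(I), which transfers an electron to 15; loss of phthalimide anion and CO2 gives tertiary radical 21, which adds to the β-carbon (C14) of butenolide 20, and the resulting radical 22 is quenched by hydrogen-atom transfer from the Hantzsch ester. The closest known reaction type is the reductive photoredox Giese coupling of tertiary N-acyloxyphthalimides with butenolides and other electron-poor alkenes. No ring is closed; the step is a bimolecular fragment union with all rings already in place. All three new stereocentres are substrate-controlled: C8 because the planar radical reacts on the convex face of the cis-fused bicycle, anti to the C9–C10 bond; C14 because the radical enters anti to the menthyloxy group on the adjacent acetal carbon C15; and C13 because the hydrogen donor approaches the lactone radical anti to the new quaternary substituent on C14, leaving the acetic acid arm cis to it. The step needs β-regioselectivity, two π-facial selectivities and a kinetic cis C13/C14 relationship: the first follows from the polarity match of the nucleophilic radical with the enoate, the facial selectivities from the resident C9 and C15 stereocentres, and the last is preserved by the non-basic medium, which cannot epimerise the lactone α-carbon. The α-substituent of 20 also makes radical 22 tertiary and suppresses oligomerisation.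

Step 15
Reactants: 23 2-[(3R,4R,5S)-5-{[(1S,2R,5S)-5-methyl-2-(propan-2-yl)cyclohexyl]oxy}-2-oxo-4-[(1R,3aR,8aS)-1,4,4-trimethyl-8-methylidenedecahydroazulen-1-yl]oxolan-3-yl]acetic acid
Product: 25 (4R)-4-{(1R)-2-hydroxy-1-[(1R,3aR,8aS)-1,4,4-trimethyl-8-methylidenedecahydroazulen-1-yl]ethyl}oxolan-2-one, via dihydroxy acid 24 (not isolated)
Conditions: Et3N (1.1 equiv), then LiBH4 (3 equiv), THF, 0 °C → rt; then 1 M HCl to pH 2–3, rt
Reagents that add atoms: none
Why: Chemoselective borohydride reduction takes the activated acetal-lactone to the C16 and C15 primary alcohols while the carboxylate is inert (the borane is trapped as Et3N·BH3), and on acidification the C16 hydroxyl closes the five-membered lactone onto C11 in preference to the six-membered alternative through the neopentyl C15 hydroxyl; no stereocentre is touched.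

Step 16
Reactants: 25 (4R)-4-{(1R)-2-hydroxy-1-[(1R,3aR,8aS)-1,4,4-trimethyl-8-methylidenedecahydroazulen-1-yl]ethyl}oxolan-2-one
Product: 26 (3S,4R)-3-hydroxy-4-{(1R)-2-hydroxy-1-[(1R,3aR,8aS)-1,4,4-trimethyl-8-methylidenedecahydroazulen-1-yl]ethyl}oxolan-2-one
Conditions: KHMDS (2.3 equiv), THF, −78 °C; then 2-(phenylsulfonyl)-3-phenyloxaziridine, −78 °C; AcOH quench
Reagents that add atoms: 2-(phenylsulfonyl)-3-phenyloxaziridine O=S(=O)(c1ccccc1)N1OC1c1ccccc1
Why: Enolate hydroxylation with an N-sulfonyloxaziridine, in which the dianion (C15 alkoxide plus lactone enolate) is oxidised at C12 on the face anti to the bulky C13 substituent, should give the trans 3-hydroxy-4-alkyl lactone.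

Step 17
Reactants: 26 (3S,4R)-3-hydroxy-4-{(1R)-2-hydroxy-1-[(1R,3aR,8aS)-1,4,4-trimethyl-8-methylidenedecahydroazulen-1-yl]ethyl}oxolan-2-one
Product: 27 (3S,4R)-4-{(1R)-2-(acetyloxy)-1-[(1R,3aR,8aS)-1,4,4-trimethyl-8-methylidenedecahydroazulen-1-yl]ethyl}-2-oxooxolan-3-yl acetate
Conditions: Ac2O, pyridine, DMAP (cat.), CH2Cl2, rt
Reagents that add atoms: acetic anhydride CC(=O)OC(C)=O
Why: DMAP-catalysed acetylation of the primary and the α-lactone secondary hydroxyl should give the target without affecting any stereocentre.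

Compound list
1 | 3-methylcyclohex-2-en-1-one | CC1=CC(=O)CCC1 | starting material
2 | [(3,3-dimethylcyclohex-1-en-1-yl)oxy]trimethylsilane | CC1(C)CCCC(O[Si](C)(C)C)=C1 | intermediate
3 | [(5,5-dimethylbicyclo[4.1.0]heptan-1-yl)oxy]trimethylsilane (racemic) | C[Si](C)(C)OC12CCCC(C)(C)C1C2 | intermediate
4 | 3-chloro-4,4-dimethylcycloheptan-1-one (racemic) | CC1(C)CCCC(=O)CC1Cl | intermediate (not isolated)
5 | 4,4-dimethylcyclohept-2-en-1-one | CC1(C)CCCC(=O)C=C1 | intermediate
6 | ethyl 4-iodobutanoate | CCOC(=O)CCCI | starting material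
7 | bis(4-ethoxy-4-oxobutyl)zinc | CCOC(=O)CCC[Zn]CCCC(=O)OCC | intermediate (not isolated)
8 | zinc enolate of ethyl 4-[(1R)-2,2-dimethyl-6-oxocycloheptyl]butanoate (enolised towards C9) | CCOC(=O)CCC[C@@H]1C=C(O[Zn]CCCC(=O)OCC)CCCC1(C)C | intermediate (not isolated)
9 | ethyl 4-[(1R)-2,2-dimethyl-6-{[(trifluoromethyl)sulfonyl]oxy}cyclohept-6-en-1-yl]butanoate | CCOC(=O)CCC[C@@H]1C=C(OS(=O)(=O)C(F)(F)F)CCCC1(C)C | intermediate
10 | ethyl 4-[(1R)-6-(hydroxymethyl)-2,2-dimethylcyclohept-6-en-1-yl]butanoate | CCOC(=O)CCC[C@@H]1C=C(CO)CCCC1(C)C | intermediate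
11 | ethyl 4-[(1R)-6-(chloromethyl)-2,2-dimethylcyclohept-6-en-1-yl]butanoate | CCOC(=O)CCC[C@@H]1C=C(CCl)CCCC1(C)C | intermediate
12 | ethyl (3aR,8aR)-4,4-dimethyl-8-methylidenedecahydroazulene-1-carboxylate (cis-fused; C1 epimers, C1 left undefined) | C=C1CCCC(C)(C)[C@@H]2CCC(C(=O)OCC)[C@H]12 | intermediate
13 | (3aR,8aR)-4,4-dimethyl-8-methylidenedecahydroazulene-1-carboxylic acid (C1 epimers, C1 left undefined) | C=C1CCCC(C)(C)[C@@H]2CCC(C(=O)O)[C@H]12 | intermediate
14 | (1S,3aR,8aS)-1,4,4-trimethyl-8-methylidenedecahydroazulene-1-carboxylic acid | C=C1CCCC(C)(C)[C@@H]2CC[C@](C)(C(=O)O)[C@H]12 | intermediate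
15 | 1,3-dioxoisoindolin-2-yl (1S,3aR,8aS)-1,4,4-trimethyl-8-methylidenedecahydroazulene-1-carboxylate | C=C1CCCC(C)(C)[C@@H]2CC[C@](C)(C(=O)ON3C(=O)c4ccccc4C3=O)[C@H]12 | intermediate
16 | (5S)-5-{[(1S,2R,5S)-5-methyl-2-(propan-2-yl)cyclohexyl]oxy}furan-2(5H)-one | O=C1O[C@H](O[C@H]2C[C@@H](C)CC[C@@H]2C(C)C)C=C1 | starting material
17 | (5S)-3,4-dibromo-5-{[(1S,2R,5S)-5-methyl-2-(propan-2-yl)cyclohexyl]oxy}oxolan-2-one (trans-dibromide, C3/C4 left undefined) | O=C1O[C@H](O[C@H]2C[C@@H](C)CC[C@@H]2C(C)C)C(Br)C1Br | intermediate (not isolated)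
18 | (5S)-3-bromo-5-{[(1S,2R,5S)-5-methyl-2-(propan-2-yl)cyclohexyl]oxy}furan-2(5H)-one | O=C1O[C@H](O[C@H]2C[C@@H](C)CC[C@@H]2C(C)C)C=C1Br | intermediate
19 | tert-butyl 2-[(5S)-5-{[(1S,2R,5S)-5-methyl-2-(propan-2-yl)cyclohexyl]oxy}-2-oxo-2,5-dihydrofuran-3-yl]acetate | O=C1O[C@H](O[C@H]2C[C@@H](C)CC[C@@H]2C(C)C)C=C1CC(=O)OC(C)(C)C | intermediate
20 | 2-[(5S)-5-{[(1S,2R,5S)-5-methyl-2-(propan-2-yl)cyclohexyl]oxy}-2-oxo-2,5-dihydrofuran-3-yl]acetic acid | O=C1O[C@H](O[C@H]2C[C@@H](C)CC[C@@H]2C(C)C)C=C1CC(=O)O | intermediate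
21 | (3aR,8aS)-1,4,4-trimethyl-8-methylidenedecahydroazulen-1-yl radical (C8 radical) | C=C1CCCC(C)(C)[C@@H]2CC[C](C)[C@H]12 | intermediate (not isolated)
22 | C13 (lactone α-carbon) radical formed by addition of 21 to 20 | C=C1CCCC(C)(C)[C@@H]2CC[C@@](C)([C@@H]3[C@@H](O[C@H]4C[C@@H](C)CC[C@@H]4C(C)C)OC(=O)[C]3CC(=O)O)[C@H]12 | intermediate (not isolated)
23 | 2-[(3R,4R,5S)-5-{[(1S,2R,5S)-5-methyl-2-(propan-2-yl)cyclohexyl]oxy}-2-oxo-4-[(1R,3aR,8aS)-1,4,4-trimethyl-8-methylidenedecahydroazulen-1-yl]oxolan-3-yl]acetic acid | C=C1CCCC(C)(C)[C@@H]2CC[C@@](C)([C@@H]3[C@@H](O[C@H]4C[C@@H](C)CC[C@@H]4C(C)C)OC(=O)[C@@H]3CC(=O)O)[C@H]12 | intermediate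
24 | (3R,4R)-5-hydroxy-3-(hydroxymethyl)-4-[(1R,3aR,8aS)-1,4,4-trimethyl-8-methylidenedecahydroazulen-1-yl]pentanoic acid | C=C1CCCC(C)(C)[C@@H]2CC[C@@](C)([C@H](CO)[C@H](CO)CC(=O)O)[C@H]12 | intermediate (not isolated)
25 | (4R)-4-{(1R)-2-hydroxy-1-[(1R,3aR,8aS)-1,4,4-trimethyl-8-methylidenedecahydroazulen-1-yl]ethyl}oxolan-2-one | C=C1CCCC(C)(C)[C@@H]2CC[C@@](C)([C@H](CO)[C@@H]3COC(=O)C3)[C@H]12 | intermediate
26 | (3S,4R)-3-hydroxy-4-{(1R)-2-hydroxy-1-[(1R,3aR,8aS)-1,4,4-trimethyl-8-methylidenedecahydroazulen-1-yl]ethyl}oxolan-2-one | C=C1CCCC(C)(C)[C@@H]2CC[C@@](C)([C@H](CO)[C@@H]3COC(=O)[C@H]3O)[C@H]12 | intermediate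
27 | (3S,4R)-4-{(1R)-2-(acetyloxy)-1-[(1R,3aR,8aS)-1,4,4-trimethyl-8-methylidenedecahydroazulen-1-yl]ethyl}-2-oxooxolan-3-yl acetate (CNP0234964.1) | C=C1CCCC(C)(C)[C@@H]2CC[C@@](C)([C@H](COC(C)=O)[C@@H]3COC(=O)[C@H]3OC(C)=O)[C@H]12 | target

Total step count: 17. Longest linear sequence: 14 steps (steps 1–10, then 14–17); steps 11–13 form the three-step acceptor branch.

Steps most likely to fail

1. Step 14. Addition of the hindered tertiary radical to the trisubstituted, α-substituted butenolide may be slow enough that the radical is simply reduced, and hydrogen-atom transfer at C13 may occur with poor facial selectivity. The fallback sets out from 15 and 16 and returns at 23. Ester 15 is coupled under the same photoredox conditions with the unsubstituted, more reactive butenolide 16 to give (4R,5S)-5-(menthyloxy)-4-(hydroazulenyl)oxolan-2-one F1. Its lithium enolate (LiHMDS, THF, −78 °C) is added to allyl glyoxylate to give the aldol adduct F2, which is dehydrated (MsCl, Et3N, then DBU) to the alkylidene lactone F3. Copper hydride conjugate reduction ([(Ph3P)CuH]6, toluene, 2,6-di-tert-butylphenol as proton source) then sets C13 by protonation of the enolate anti to the C14 substituent, giving the allyl ester of 23, F4. Pd(PPh3)4 and morpholine in THF remove the allyl group to give 23.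

2. Step 7. Intermolecular Claisen condensation of the non-stabilised potassium enolate, or direct displacement at the primary chloride, may outrun the SN2′ ring closure. The fallback sets out from 10 and returns at 12. Alcohol 10 is converted (ClCO2Me, pyridine, CH2Cl2) into the allylic methyl carbonate F5. Pd(PPh3)4 ionises it to a π-allylpalladium complex, so that C9 becomes electrophilic independently of the leaving-group carbon, and the lithium ester enolate (LiHMDS, THF, 0 °C → rt) attacks C9 in the 5-exo mode to give 12.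

3. Step 15. The free acid may consume hydride to form acyloxyborohydrides that reduce the C11 carboxyl or hydroborate the methylidene group, and alkoxide formed during the reduction may epimerise C13 before the lactone is consumed. The fallback sets out from 15 and 19 (step 13 is omitted) and returns at 25. Ester 15 is coupled under the step-14 conditions with tert-butyl ester 19 to give the tert-butyl ester of 23, F6. LiBH4 (THF, 0 °C) reduces only the acetal-lactone, giving the diol tert-butyl ester F7 and menthol. Catalytic NaH in THF then closes the five-membered lactone through the C16 alkoxide with loss of tert-butanol to give 25.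

Further compounds
F1 | step 14 | (4R,5S)-5-{[(1S,2R,5S)-5-methyl-2-(propan-2-yl)cyclohexyl]oxy}-4-[(1R,3aR,8aS)-1,4,4-trimethyl-8-methylidenedecahydroazulen-1-yl]oxolan-2-one | C=C1CCCC(C)(C)[C@@H]2CC[C@@](C)([C@H]3CC(=O)O[C@@H]3O[C@H]4C[C@@H](C)CC[C@@H]4C(C)C)[C@H]12
F2 | step 14 | allyl 2-hydroxy-2-[(4R,5S)-5-(menthyloxy)-2-oxo-4-(hydroazulenyl)oxolan-3-yl]acetate (aldol adduct, new centres undefined) | C=C1CCCC(C)(C)[C@@H]2CC[C@@](C)([C@H]3C(C(O)C(=O)OCC=C)C(=O)O[C@@H]3O[C@H]4C[C@@H](C)CC[C@@H]4C(C)C)[C@H]12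
F3 | step 14 | allyl 2-[(4S,5S)-5-(menthyloxy)-2-oxo-4-(hydroazulenyl)oxolan-3-ylidene]acetate (alkene geometry undefined) | C=C1CCCC(C)(C)[C@@H]2CC[C@@](C)([C@H]3C(=CC(=O)OCC=C)C(=O)O[C@@H]3O[C@H]4C[C@@H](C)CC[C@@H]4C(C)C)[C@H]12
F4 | step 14 | allyl 2-[(3R,4R,5S)-5-{[(1S,2R,5S)-5-methyl-2-(propan-2-yl)cyclohexyl]oxy}-2-oxo-4-[(1R,3aR,8aS)-1,4,4-trimethyl-8-methylidenedecahydroazulen-1-yl]oxolan-3-yl]acetate | C=C1CCCC(C)(C)[C@@H]2CC[C@@](C)([C@@H]3[C@@H](O[C@H]4C[C@@H](C)CC[C@@H]4C(C)C)OC(=O)[C@@H]3CC(=O)OCC=C)[C@H]12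
F5 | step 7 | ethyl 4-[(1R)-6-{[(methoxycarbonyl)oxy]methyl}-2,2-dimethylcyclohept-6-en-1-yl]butanoate | CCOC(=O)CCC[C@@H]1C=C(COC(=O)OC)CCCC1(C)C
F6 | step 15 | tert-butyl 2-[(3R,4R,5S)-5-{[(1S,2R,5S)-5-methyl-2-(propan-2-yl)cyclohexyl]oxy}-2-oxo-4-[(1R,3aR,8aS)-1,4,4-trimethyl-8-methylidenedecahydroazulen-1-yl]oxolan-3-yl]acetate | C=C1CCCC(C)(C)[C@@H]2CC[C@@](C)([C@@H]3[C@@H](O[C@H]4C[C@@H](C)CC[C@@H]4C(C)C)OC(=O)[C@@H]3CC(=O)OC(C)(C)C)[C@H]12
F7 | step 15 | tert-butyl (3R,4R)-5-hydroxy-3-(hydroxymethyl)-4-[(1R,3aR,8aS)-1,4,4-trimethyl-8-methylidenedecahydroazulen-1-yl]pentanoate | C=C1CCCC(C)(C)[C@@H]2CC[C@@](C)([C@H](CO)[C@H](CO)CC(=O)OC(C)(C)C)[C@H]12
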